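**Plan**

- Retrosynthesis: the acetate and the enal are traced back to a C9 aldehyde and a C10 N-methoxy-N-methyl amide. Then the C1–C2 bond of ring B is cut, followed by the C3=C4 alkene (olefination), the C4–C4a bond (formylation) and the C1–guaiacyl bond (Grignard addition).
- The C1–C2 cut rests on two features: C1 is para-hydroxybenzylic on the guaiacyl ring and can be flattened to a p-quinone methide, and C2 is alpha to C9, which as an aldehyde gives a dienamine nucleophilic at C2. The cis C3=C4 bond holds C2 next to C1.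
- Forward: the two aromatic rings are bought. A ring A aldehyde and a guaiacyl Grignard reagent give the racemic diaryl carbinol, the chain C4–C3(C10)–C2–C9 is attached by formylation and olefination, and ring B (the only ring made) closes last. Reduction, acetylation, amide-to-aldehyde reduction and phenol release finish the target.
- Stereochemistry: both centres arise in the ring closure. An (R)-diarylprolinol silyl ether fixes the enamine face at C2, the closure places C1 trans to it, and both carbinol enantiomers converge on the same planar quinone methide.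

Key step: step 12

Remark: locants follow the 1,2-dihydronaphthalene core (C1 diaryl methine, C2, C3, C4, C4a–C8a); C9 is the CH2OAc carbon and C10 the formyl carbon. The target is the trans (1S,2R) isomer. Compounds 8–11 and 15–17 are racemic at the carbinol carbon.

**Step 1**
Reactants: 1 2,3-dihydroxybenzaldehyde
Product: 2 3-hydroxy-2-methoxybenzaldehyde
Conditions: NaH (1.0 equiv), DMSO, rt; MeI (1.0 equiv)
Reagents that add atoms: iodomethane, CI
Why: Williamson etherification of the monosodium salt: with one equivalent of base only the more acidic 2-OH (ortho to and conjugated with the formyl group) is deprotonated, so methylation should occur at O2 and leave the 3-OH free.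

**Step 2**
Reactants: 2 3-hydroxy-2-methoxybenzaldehyde
Product: 3 6-bromo-3-hydroxy-2-methoxybenzaldehyde
Conditions: NBS (1.0 equiv), MeCN, 0 °C → rt
Reagents that add atoms: N-bromosuccinimide, O=C1CCC(=O)N1Br
Why: Electrophilic aromatic bromination directed para to the free 3-hydroxyl (C6, ortho to the formyl group), as in the para-bromination of 3-hydroxybenzaldehyde; the twisted 2-methoxy group is the weaker director.

**Step 3**
Reactants: 3 6-bromo-3-hydroxy-2-methoxybenzaldehyde
Product: 4 6-bromo-3-(tert-butyldimethylsilyloxy)-2-methoxybenzaldehyde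
Conditions: TBSCl, imidazole, DMF, rt
Reagents that add atoms: tert-butyldimethylsilyl chloride, CC(C)(C)[Si](C)(C)Cl
Why: Standard silylation of a phenol; the silyl ether masks the ring A phenol against the organometallic steps.

**Step 4**
Reactants: 5 4-bromo-2-methoxyphenol
Product: 6 (4-bromo-2-methoxyphenoxy)(tert-butyl)dimethylsilane
Conditions: TBSCl, imidazole, DMF, rt
Reagents that add atoms: tert-butyldimethylsilyl chloride, CC(C)(C)[Si](C)(C)Cl
Why: Standard silylation of a phenol so that the aryl bromide can be converted into a Grignard reagent.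

**Step 5**
Reactants: 6 (4-bromo-2-methoxyphenoxy)(tert-butyl)dimethylsilane; 4 6-bromo-3-(tert-butyldimethylsilyloxy)-2-methoxybenzaldehyde
Product: 8 rac-[6-bromo-3-(tert-butyldimethylsilyloxy)-2-methoxyphenyl][4-(tert-butyldimethylsilyloxy)-3-methoxyphenyl]methanol, via aryl Grignard reagent 7 (not isolated)
Conditions: 6, Mg, THF, 50 °C; then 4, THF, 0 °C; sat. aq. NH4Cl
Reagents that add atoms: none
Why: Grignard formation and 1,2-addition to the aldehyde form the C1–aryl bond; the aryl bromide of 4 should not exchange with an aryl Grignard reagent at 0 °C, and the racemic carbinol is acceptable because C1 is planarised later.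

**Step 6**
Reactants: 8 rac-[6-bromo-3-(tert-butyldimethylsilyloxy)-2-methoxyphenyl][4-(tert-butyldimethylsilyloxy)-3-methoxyphenyl]methanol
Product: 9 rac-{[6-bromo-3-(tert-butyldimethylsilyloxy)-2-methoxyphenyl][4-(tert-butyldimethylsilyloxy)-3-methoxyphenyl]methoxy}triethylsilane
Conditions: TESCl, imidazole, DMAP (cat.), DMF, rt
Reagents that add atoms: chlorotriethylsilane, CC[Si](Cl)(CC)CC
Why: Silylation of the secondary alcohol; the triethylsilyl ether blocks lactol formation and oxa-Michael addition in the next steps and is later removed by dilute acid.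

**Step 7**
Reactants: 9 rac-{[6-bromo-3-(tert-butyldimethylsilyloxy)-2-methoxyphenyl][4-(tert-butyldimethylsilyloxy)-3-methoxyphenyl]methoxy}triethylsilane
Product: 11 rac-4-(tert-butyldimethylsilyloxy)-2-{[4-(tert-butyldimethylsilyloxy)-3-methoxyphenyl](triethylsilyloxy)methyl}-3-methoxybenzaldehyde, via aryllithium 10 (not isolated)
Conditions: t-BuLi (2.0 equiv), Et2O, −78 °C; DMF, −78 → 0 °C; H2O
Reagents that add atoms: N,N-dimethylformamide, CN(C)C=O
Why: Bromine–lithium exchange followed by formylation with DMF; in ether at −78 °C exchange and trapping should outrun retro-Brook migration of the benzylic silyl group.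

**Step 8**
Reactants: 12 diethyl (N-methoxy-N-methylcarbamoylmethyl)phosphonate; 13 bromoacetaldehyde dimethyl acetal
Product: 14 diethyl {4,4-dimethoxy-1-[methoxy(methyl)amino]-1-oxobutan-2-yl}phosphonate
Conditions: NaH (1.0 equiv), DMF, 0 °C; 13, NaI (cat.), 70 °C
Reagents that add atoms: none
Why: SN2 C-alkylation of the stabilised phosphonate carbanion, as practised for phosphonoacetates with bromoacetaldehyde acetals; iodide catalysis and heat compensate for the sluggish electrophile.

**Step 9**
Reactants: 11 rac-4-(tert-butyldimethylsilyloxy)-2-{[4-(tert-butyldimethylsilyloxy)-3-methoxyphenyl](triethylsilyloxy)methyl}-3-methoxybenzaldehyde; 14 diethyl {4,4-dimethoxy-1-[methoxy(methyl)amino]-1-oxobutan-2-yl}phosphonate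
Product: 15 rac-(E)-3-[4-(tert-butyldimethylsilyloxy)-2-{[4-(tert-butyldimethylsilyloxy)-3-methoxyphenyl](triethylsilyloxy)methyl}-3-methoxyphenyl]-2-(2,2-dimethoxyethyl)-N-methoxy-N-methylprop-2-enamide
Conditions: NaH, THF, 0 → 40 °C
Reagents that add atoms: none
Why: Horner–Wadsworth–Emmons olefination; the α-branched stabilised phosphonate should give mainly the (E)-alkene, with the aryl group trans to the amide and therefore cis to the CH2 that becomes C2.

**Step 10**
Reactants: 15 rac-(E)-3-[4-(tert-butyldimethylsilyloxy)-2-{[4-(tert-butyldimethylsilyloxy)-3-methoxyphenyl](triethylsilyloxy)methyl}-3-methoxyphenyl]-2-(2,2-dimethoxyethyl)-N-methoxy-N-methylprop-2-enamide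
Product: 16 rac-(E)-2-(2,2-dimethoxyethyl)-3-[4-hydroxy-2-{(4-hydroxy-3-methoxyphenyl)(triethylsilyloxy)methyl}-3-methoxyphenyl]-N-methoxy-N-methylprop-2-enamide
Conditions: TBAF/AcOH (1:1, 2.2 equiv), THF, 0 °C → rt; used crude
Reagents that add atoms: none
Why: Fluoride cleavage of the two aryl silyl ethers, which are far more labile to fluoride than the hindered secondary triethylsilyl ether; the acetic acid buffer prevents phenoxide-driven elimination and oxa-Michael addition, and any carbinol already released converges in step 11.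

**Step 11**
Reactants: 16 rac-(E)-2-(2,2-dimethoxyethyl)-3-[4-hydroxy-2-{(4-hydroxy-3-methoxyphenyl)(triethylsilyloxy)methyl}-3-methoxyphenyl]-N-methoxy-N-methylprop-2-enamide
Product: 17 rac-(E)-3-{4-hydroxy-2-[hydroxy(4-hydroxy-3-methoxyphenyl)methyl]-3-methoxyphenyl}-N-methoxy-N-methyl-2-(2-oxoethyl)prop-2-enamide
Conditions: 0.5 M aq. HCl–THF (1:4), 0 °C, short; NaHCO3; used at once
Reagents that add atoms: water, O
Why: Acid hydrolysis of the dimethyl acetal and the triethylsilyl ether; in the cold aqueous medium a benzylic cation, should it form, is returned to the carbinol by water faster than the unactivated aldehyde can trap it.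

**Step 12**
Reactants: 17 rac-(E)-3-{4-hydroxy-2-[hydroxy(4-hydroxy-3-methoxyphenyl)methyl]-3-methoxyphenyl}-N-methoxy-N-methyl-2-(2-oxoethyl)prop-2-enamide
Product: 19 (1S,2R)-2-formyl-7-hydroxy-1-(4-hydroxy-3-methoxyphenyl)-N,8-dimethoxy-N-methyl-1,2-dihydronaphthalene-3-carboxamide, via p-quinone methide dienamine 18 (not isolated)
Conditions: (R)-α,α-diphenylprolinol trimethylsilyl ether (20 mol%), diphenyl phosphate (30 mol%), CH2Cl2 (0.02 M), 0 °C → rt
Reagents that add atoms: none
Why: The amine condenses with the C9 aldehyde to a dienamine (N–C9=C2–C3=C4) while the phosphoric acid ionises either enantiomer of the para-hydroxybenzylic carbinol to the same planar p-quinone methide at C1 (18); C2 then adds to C1 in a 1,6-addition, the guaiacyl ring rearomatises, and hydrolysis of the iminium ion releases the C2 aldehyde and the catalyst. The closest known reactions are the diarylprolinol silyl ether-catalysed enantioselective 1,6-addition of aldehydes to p-quinone methides, the Brønsted acid generation of p-quinone methides from racemic p-hydroxybenzyl alcohols, and the aminocatalytic SN1-type α-alkylation of aldehydes with diaryl carbinols, here applied intramolecularly. Ring B closes in a 6-(enolexo)-exo-trig mode (C1–C2 bond, the C1=C1' bond of the quinone methide being exocyclic to the new ring), with the cis C3=C4 bond holding C2 within reach of C1. C2 is controlled by the catalyst, whose diphenyl(silyloxy)methyl group shields one face of the (E)-enamine so that C1 is met on the open face (R at C2 with the (R)-catalyst by the usual shielding model; the (S)-catalyst would be used if the sense proved reversed); C1 follows from the cyclic transition state, in which the quinone methide ring lies pseudo-axial, away from the peri C8 methoxy group and anti to the enamine, so the trans (1S,2R) product should result, which is also the isomer favoured by enamine-mediated equilibration at C2. The selectivities needed are C2 over C4 attack of the dienamine (C4 attack would require a four-membered ring), catalysed closure over acid-only closure through the enol (the enamine is by far the better nucleophile), and intra- over intermolecular phenol alkylation (secured by dilution).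

**Step 13**
Reactants: 19 (1S,2R)-2-formyl-7-hydroxy-1-(4-hydroxy-3-methoxyphenyl)-N,8-dimethoxy-N-methyl-1,2-dihydronaphthalene-3-carboxamide
Product: 20 (1S,2R)-7-hydroxy-1-(4-hydroxy-3-methoxyphenyl)-2-(hydroxymethyl)-N,8-dimethoxy-N-methyl-1,2-dihydronaphthalene-3-carboxamide
Conditions: NaBH4, MeOH–THF, −20 °C; crude 19 used without delay, 20 carried on at once
Reagents that add atoms: none
Why: Chemoselective borohydride reduction of the aldehyde beside the N-methoxy-N-methyl amide; low temperature and immediate processing avoid epimerisation or alkene migration before, and lactonisation of the hydroxy amide after, and no stereocentre is touched.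

**Step 14**
Reactants: 20 (1S,2R)-7-hydroxy-1-(4-hydroxy-3-methoxyphenyl)-2-(hydroxymethyl)-N,8-dimethoxy-N-methyl-1,2-dihydronaphthalene-3-carboxamide
Product: 21 [(1S,2R)-7-acetoxy-1-(4-acetoxy-3-methoxyphenyl)-8-methoxy-3-[methoxy(methyl)carbamoyl]-1,2-dihydronaphthalen-2-yl]methyl acetate
Conditions: Ac2O, pyridine, DMAP (cat.), CH2Cl2, 0 °C → rt
Reagents that add atoms: acetic anhydride, CC(=O)OC(C)=O
Why: DMAP-catalysed acylation of the primary alcohol and both phenols installs the C9 acetate and masks the phenols for the hydride step.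

**Step 15**
Reactants: 21 [(1S,2R)-7-acetoxy-1-(4-acetoxy-3-methoxyphenyl)-8-methoxy-3-[methoxy(methyl)carbamoyl]-1,2-dihydronaphthalen-2-yl]methyl acetate
Product: 22 [(1S,2R)-7-acetoxy-1-(4-acetoxy-3-methoxyphenyl)-3-formyl-8-methoxy-1,2-dihydronaphthalen-2-yl]methyl acetate
Conditions: Cp2Zr(H)Cl (1.5–2 equiv), THF, rt, short; H2O/silica
Reagents that add atoms: none
Why: Hydrozirconation of the amide carbonyl gives a stable zirconated hemiaminal that collapses to the aldehyde on work-up; this reduction of tertiary and N-methoxy-N-methyl amides is known to spare esters and conjugated alkenes.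

**Step 16**
Reactants: 22 [(1S,2R)-7-acetoxy-1-(4-acetoxy-3-methoxyphenyl)-3-formyl-8-methoxy-1,2-dihydronaphthalen-2-yl]methyl acetate
Product: 23 [(1S,2R)-3-formyl-7-hydroxy-1-(4-hydroxy-3-methoxyphenyl)-8-methoxy-1,2-dihydronaphthalen-2-yl]methyl acetate
Conditions: NH4OAc (excess), MeOH–H2O (4:1), rt
Reagents that add atoms: none
Why: Chemoselective transesterification of the aryl acetates (phenoxide is the better leaving group) under near-neutral ammonium acetate catalysis should leave the primary alkyl acetate, the enal and both stereocentres intact.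

**Compound list**

1 | 2,3-dihydroxybenzaldehyde | O=Cc1cccc(O)c1O | starting material
2 | 3-hydroxy-2-methoxybenzaldehyde | COc1c(O)cccc1C=O | intermediate
3 | 6-bromo-3-hydroxy-2-methoxybenzaldehyde | COc1c(O)ccc(Br)c1C=O | intermediate
4 | 6-bromo-3-(tert-butyldimethylsilyloxy)-2-methoxybenzaldehyde | COc1c(O[Si](C)(C)C(C)(C)C)ccc(Br)c1C=O | intermediate
5 | 4-bromo-2-methoxyphenol | COc1cc(Br)ccc1O | starting material
6 | (4-bromo-2-methoxyphenoxy)(tert-butyl)dimethylsilane | COc1cc(Br)ccc1O[Si](C)(C)C(C)(C)C | intermediate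
7 | [4-(tert-butyldimethylsilyloxy)-3-methoxyphenyl]magnesium bromide (not isolated) | COc1cc([Mg]Br)ccc1O[Si](C)(C)C(C)(C)C | intermediate
8 | rac-[6-bromo-3-(tert-butyldimethylsilyloxy)-2-methoxyphenyl][4-(tert-butyldimethylsilyloxy)-3-methoxyphenyl]methanol | COc1cc(C(O)c2c(Br)ccc(O[Si](C)(C)C(C)(C)C)c2OC)ccc1O[Si](C)(C)C(C)(C)C | intermediate
9 | rac-{[6-bromo-3-(tert-butyldimethylsilyloxy)-2-methoxyphenyl][4-(tert-butyldimethylsilyloxy)-3-methoxyphenyl]methoxy}triethylsilane | COc1cc(C(O[Si](CC)(CC)CC)c2c(Br)ccc(O[Si](C)(C)C(C)(C)C)c2OC)ccc1O[Si](C)(C)C(C)(C)C | intermediate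
10 | rac-aryllithium from 9 (Li in place of Br; not isolated) | COc1cc(C(O[Si](CC)(CC)CC)c2c([Li])ccc(O[Si](C)(C)C(C)(C)C)c2OC)ccc1O[Si](C)(C)C(C)(C)C | intermediate
11 | rac-4-(tert-butyldimethylsilyloxy)-2-{[4-(tert-butyldimethylsilyloxy)-3-methoxyphenyl](triethylsilyloxy)methyl}-3-methoxybenzaldehyde | COc1cc(C(O[Si](CC)(CC)CC)c2c(C=O)ccc(O[Si](C)(C)C(C)(C)C)c2OC)ccc1O[Si](C)(C)C(C)(C)C | intermediate
12 | diethyl (N-methoxy-N-methylcarbamoylmethyl)phosphonate | CCOP(=O)(CC(=O)N(C)OC)OCC | starting material
13 | bromoacetaldehyde dimethyl acetal | COC(CBr)OC | starting material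
14 | diethyl {4,4-dimethoxy-1-[methoxy(methyl)amino]-1-oxobutan-2-yl}phosphonate | CCOP(=O)(OCC)C(CC(OC)OC)C(=O)N(C)OC | intermediate
15 | rac-(E)-3-[4-(tert-butyldimethylsilyloxy)-2-{[4-(tert-butyldimethylsilyloxy)-3-methoxyphenyl](triethylsilyloxy)methyl}-3-methoxyphenyl]-2-(2,2-dimethoxyethyl)-N-methoxy-N-methylprop-2-enamide | COc1cc(C(O[Si](CC)(CC)CC)c2c(/C=C(\CC(OC)OC)C(=O)N(C)OC)ccc(O[Si](C)(C)C(C)(C)C)c2OC)ccc1O[Si](C)(C)C(C)(C)C | intermediate
16 | rac-(E)-2-(2,2-dimethoxyethyl)-3-[4-hydroxy-2-{(4-hydroxy-3-methoxyphenyl)(triethylsilyloxy)methyl}-3-methoxyphenyl]-N-methoxy-N-methylprop-2-enamide | COc1cc(C(O[Si](CC)(CC)CC)c2c(/C=C(\CC(OC)OC)C(=O)N(C)OC)ccc(O)c2OC)ccc1O | intermediate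
17 | rac-(E)-3-{4-hydroxy-2-[hydroxy(4-hydroxy-3-methoxyphenyl)methyl]-3-methoxyphenyl}-N-methoxy-N-methyl-2-(2-oxoethyl)prop-2-enamide | COc1cc(C(O)c2c(/C=C(\CC=O)C(=O)N(C)OC)ccc(O)c2OC)ccc1O | intermediate
18 | p-quinone methide dienamine from 17 and the (R)-catalyst (not isolated) | COC1=CC(=Cc2c(/C=C(\C=C\N3CCC[C@@H]3C(O[Si](C)(C)C)(c3ccccc3)c3ccccc3)C(=O)N(C)OC)ccc(O)c2OC)C=CC1=O | intermediate
19 | (1S,2R)-2-formyl-7-hydroxy-1-(4-hydroxy-3-methoxyphenyl)-N,8-dimethoxy-N-methyl-1,2-dihydronaphthalene-3-carboxamide | COc1cc([C@H]2c3c(ccc(O)c3OC)C=C(C(=O)N(C)OC)[C@@H]2C=O)ccc1O | intermediate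
20 | (1S,2R)-7-hydroxy-1-(4-hydroxy-3-methoxyphenyl)-2-(hydroxymethyl)-N,8-dimethoxy-N-methyl-1,2-dihydronaphthalene-3-carboxamide | COc1cc([C@H]2c3c(ccc(O)c3OC)C=C(C(=O)N(C)OC)[C@@H]2CO)ccc1O | intermediate
21 | [(1S,2R)-7-acetoxy-1-(4-acetoxy-3-methoxyphenyl)-8-methoxy-3-[methoxy(methyl)carbamoyl]-1,2-dihydronaphthalen-2-yl]methyl acetate | COc1cc([C@H]2c3c(ccc(OC(C)=O)c3OC)C=C(C(=O)N(C)OC)[C@@H]2COC(C)=O)ccc1OC(C)=O | intermediate
22 | [(1S,2R)-7-acetoxy-1-(4-acetoxy-3-methoxyphenyl)-3-formyl-8-methoxy-1,2-dihydronaphthalen-2-yl]methyl acetate | COc1cc([C@H]2c3c(ccc(OC(C)=O)c3OC)C=C(C=O)[C@@H]2COC(C)=O)ccc1OC(C)=O | intermediate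
23 | [(1S,2R)-3-formyl-7-hydroxy-1-(4-hydroxy-3-methoxyphenyl)-8-methoxy-1,2-dihydronaphthalen-2-yl]methyl acetate | COc1cc([C@H]2c3c(ccc(O)c3OC)C=C(C=O)[C@@H]2COC(C)=O)ccc1O | target

**Step count**

Total: 16 steps. Longest linear sequence: 14 steps (steps 1–3, 5–7, 9–16).

**Steps most likely to fail**

1. Step 12. The risk is insufficient facial discrimination between the enamine and the quinone methide, or acid-only closure through the enol, either of which would erode enantiomeric purity. The fallback replaces catalytic control by resolution. From 17, closure with pyrrolidine (20 mol%) and diphenyl phosphate in CH2Cl2 should give the racemic trans aldehyde F1. Reduction with NaBH4 in MeOH at −20 °C gives the racemic trans alcohol F2. Preparative chromatography on a polysaccharide chiral stationary phase separates the (1S,2R) enantiomer, which is 20, and the route continues with step 14.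

2. Step 11. The risk is acid-promoted ionisation of the free para-hydroxybenzylic carbinol while the acetal is being hydrolysed, leading to uncatalysed ring closure, ether formation or oligomerisation. The fallback releases the aldehyde oxidatively and uses no acid. Compound 12 is C-allylated (NaH, allyl bromide, THF) to the allyl phosphonate F3. Olefination of 11 with F3 (NaH, THF) gives the (E)-allyl acrylamide F4. OsO4 (cat.)/NaIO4/2,6-lutidine in dioxane–water should cleave only the terminal alkene and give the tris-silylated aldehyde F5. TBAF/AcOH in THF then removes the three silyl groups and delivers 17.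

3. Step 15. The risk is sluggish or unselective hydride transfer from zirconium at the hindered conjugated amide (competing attack on the aryl acetates or hydrozirconation of the C3=C4 bond). The fallback reduces before acylating and then acylates chemoselectively. From 20, excess DIBAL-H in THF at −78 °C reduces the N-methoxy-N-methyl amide through its stable chelate to the trihydroxy enal F6. Immobilised Candida antarctica lipase B with vinyl acetate should then acetylate only the primary hydroxyl and give 23 directly.

**Further compounds**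

F1 | step 12 | rac-trans-2-formyl-7-hydroxy-1-(4-hydroxy-3-methoxyphenyl)-N,8-dimethoxy-N-methyl-1,2-dihydronaphthalene-3-carboxamide (1:1 mixture of 19 and its enantiomer) | COc1cc([C@H]2c3c(ccc(O)c3OC)C=C(C(=O)N(C)OC)[C@@H]2C=O)ccc1O.COc1cc([C@@H]2c3c(ccc(O)c3OC)C=C(C(=O)N(C)OC)[C@H]2C=O)ccc1O
F2 | step 12 | rac-trans-7-hydroxy-1-(4-hydroxy-3-methoxyphenyl)-2-(hydroxymethyl)-N,8-dimethoxy-N-methyl-1,2-dihydronaphthalene-3-carboxamide (1:1 mixture of 20 and its enantiomer) | COc1cc([C@H]2c3c(ccc(O)c3OC)C=C(C(=O)N(C)OC)[C@@H]2CO)ccc1O.COc1cc([C@@H]2c3c(ccc(O)c3OC)C=C(C(=O)N(C)OC)[C@H]2CO)ccc1O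
F3 | step 11 | diethyl {1-[methoxy(methyl)amino]-1-oxopent-4-en-2-yl}phosphonate | CCOP(=O)(OCC)C(CC=C)C(=O)N(C)OC
F4 | step 11 | rac-(E)-2-allyl-3-[4-(tert-butyldimethylsilyloxy)-2-{[4-(tert-butyldimethylsilyloxy)-3-methoxyphenyl](triethylsilyloxy)methyl}-3-methoxyphenyl]-N-methoxy-N-methylprop-2-enamide | COc1cc(C(O[Si](CC)(CC)CC)c2c(/C=C(\CC=C)C(=O)N(C)OC)ccc(O[Si](C)(C)C(C)(C)C)c2OC)ccc1O[Si](C)(C)C(C)(C)C
F5 | step 11 | rac-(E)-3-[4-(tert-butyldimethylsilyloxy)-2-{[4-(tert-butyldimethylsilyloxy)-3-methoxyphenyl](triethylsilyloxy)methyl}-3-methoxyphenyl]-N-methoxy-N-methyl-2-(2-oxoethyl)prop-2-enamide | COc1cc(C(O[Si](CC)(CC)CC)c2c(/C=C(\CC=O)C(=O)N(C)OC)ccc(O[Si](C)(C)C(C)(C)C)c2OC)ccc1O[Si](C)(C)C(C)(C)C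
F6 | step 15 | (1S,2R)-7-hydroxy-1-(4-hydroxy-3-methoxyphenyl)-2-(hydroxymethyl)-8-methoxy-1,2-dihydronaphthalene-3-carbaldehyde | COc1cc([C@H]2c3c(ccc(O)c3OC)C=C(C=O)[C@@H]2CO)ccc1O
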